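**Plan**
- Ring numbering: C1 (bears C7H2OBz), C2 (=CH), C3 (OMe), C4 (OH), C5 (OBz), C6 (OH); O3–O7 are the oxygens on C3–C7. Retrosynthesis cuts the two benzoate C–O bonds, then C1–C7 (C7 from CO through a C1 enol triflate), then O3–CH3, then the ring bond C2–C3.
- Enabling feature: the six-membered carbocycle carries oxygen on C3, C4, C5 and C6 and has C1 as a latent ketone, so ring atoms C3, C4, C5, C6, C1, C2 are sugar C-1 to C-6 of a D-altro hex-5-enopyranoside and only C2–C3 is missing.
- Forward: methyl α-D-glucopyranoside → 4,6-acetal → 2,3-anhydro-manno epoxide → 3-O-allyl altroside → PMB on O-2 and O-4 → 6-iodide → enol ether → carbocycle (the only ring formed, step 8) → O3 methyl ether → C1 triflate → C7 ester → deallylation, reduction, benzoylation, PMB removal.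
- Stereochemistry: C6 is sugar C-4 of D-glucose, untouched. C4 and C5 are sugar C-2 and C-3, each inverted once (epoxide closure, then trans-diaxial opening). C3 is set in the aldol ring closure by the chair transition state.

Key step: step 8

Remark: the 4-methoxybenzylidene acetal is taken as its thermodynamic (R) isomer (aryl equatorial); this centre disappears in step 5. "Sugar C-n" denotes carbohydrate locants; all other locants are those of the target ring. PMB = 4-methoxybenzyl.

Step 1
Reactants: 1 methyl α-D-glucopyranoside; 2 4-methoxybenzaldehyde dimethyl acetal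
Product: 3 methyl 4,6-O-[(R)-4-methoxybenzylidene]-α-D-glucopyranoside
Conditions: 2 (1.2 equiv), camphorsulfonic acid (cat.), DMF, 60 °C, reduced pressure
Reagents that add atoms: 4-methoxybenzaldehyde dimethyl acetal (2), COC(OC)c1ccc(OC)cc1
Why: Acid-catalysed transacetalisation should give the thermodynamically favoured trans-fused 1,3-dioxane across O-4/O-6 with equatorial aryl, removal of methanol driving the equilibrium.

Step 2
Reactants: 3 methyl 4,6-O-[(R)-4-methoxybenzylidene]-α-D-glucopyranoside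
Product: 5 methyl 2,3-anhydro-4,6-O-[(R)-4-methoxybenzylidene]-α-D-mannopyranoside, via 2-O-tosyl glucoside 4 (not isolated)
Conditions: NaH (2.5 equiv), DMF, 0 °C → rt; then N-tosylimidazole (1.1 equiv), rt
Reagents that add atoms: none
Why: The more acidic O-2 of the α-glucoside is sulfonylated selectively and the O-3 alkoxide then displaces the tosylate intramolecularly (SN2, inversion at sugar C-2), giving the β-face manno epoxide.

Step 3
Reactants: 5 methyl 2,3-anhydro-4,6-O-[(R)-4-methoxybenzylidene]-α-D-mannopyranoside; 6 allyl alcohol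
Product: 7 methyl 3-O-allyl-4,6-O-[(R)-4-methoxybenzylidene]-α-D-altropyranoside
Conditions: NaH (1.5 equiv) in allyl alcohol (solvent), 90 °C
Reagents that add atoms: allyl alcohol (6), C=CCO
Why: Alkoxide opening of the conformationally locked epoxide follows the Fürst–Plattner rule, so attack occurs at sugar C-3 from the α face (trans-diaxial, inversion at C-3) and leaves the axial 2-OH of the D-altro array.

Step 4
Reactants: 7 methyl 3-O-allyl-4,6-O-[(R)-4-methoxybenzylidene]-α-D-altropyranoside; 8 4-methoxybenzyl chloride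
Product: 9 methyl 3-O-allyl-2-O-(4-methoxybenzyl)-4,6-O-[(R)-4-methoxybenzylidene]-α-D-altropyranoside
Conditions: NaH (1.5 equiv), 8 (1.3 equiv), Bu4NI (cat.), DMF, 0 °C → rt
Reagents that add atoms: 4-methoxybenzyl chloride (8), COc1ccc(CCl)cc1
Why: Williamson etherification of the only free hydroxyl; no stereocentre is touched.

Step 5
Reactants: 9 methyl 3-O-allyl-2-O-(4-methoxybenzyl)-4,6-O-[(R)-4-methoxybenzylidene]-α-D-altropyranoside
Product: 10 methyl 3-O-allyl-2,4-bis-O-(4-methoxybenzyl)-α-D-altropyranoside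
Conditions: i-Bu2AlH (3 equiv), toluene, −40 → 0 °C; aq. potassium sodium tartrate work-up
Reagents that add atoms: none
Why: Regioselective reductive acetal opening: the aluminium hydride binds the less hindered primary O-6, the C–O6 bond ionises and hydride reduces the oxocarbenium ion held on O-4, which should leave the 4-O-PMB ether and a free 6-OH.

Step 6
Reactants: 10 methyl 3-O-allyl-2,4-bis-O-(4-methoxybenzyl)-α-D-altropyranoside
Product: 11 methyl 3-O-allyl-6-deoxy-6-iodo-2,4-bis-O-(4-methoxybenzyl)-α-D-altropyranoside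
Conditions: I2, PPh3, imidazole, toluene, 60 °C
Reagents that add atoms: iodine, II
Why: Appel-type (Garegg–Samuelsson) iodination, in which iodide displaces the primary alkoxyphosphonium ion at unhindered sugar C-6.

Step 7
Reactants: 11 methyl 3-O-allyl-6-deoxy-6-iodo-2,4-bis-O-(4-methoxybenzyl)-α-D-altropyranoside
Product: 12 methyl 3-O-allyl-6-deoxy-2,4-bis-O-(4-methoxybenzyl)-α-D-arabino-hex-5-enopyranoside
Conditions: KOt-Bu (1.5 equiv), THF, 0 °C → rt
Reagents that add atoms: none
Why: E2 dehydroiodination across sugar C-5/C-6 gives the exocyclic enol ether; the ether protecting groups are inert to the base at this temperature.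

Step 8
Reactants: 12 methyl 3-O-allyl-6-deoxy-2,4-bis-O-(4-methoxybenzyl)-α-D-arabino-hex-5-enopyranoside
Product: 15 (2S,3S,4R,5R)-3-(allyloxy)-5-hydroxy-2,4-bis(4-methoxybenzyloxy)cyclohexan-1-one, via mercurio hemiketal 13 (not isolated), via mercurio keto aldehyde 14 (not isolated)
Conditions: Hg(OCOCF3)2 (10 mol %), acetone–H2O (4:1), rt
Reagents that add atoms: water, O
Why: Ferrier carbocyclization: divalent mercury and water add across the electron-rich exocyclic enol ether (sugar C-5/C-6) to give hemiketal 13, which ring-opens and sheds methanol to the acyclic α-mercurio ketone aldehyde 14; its mercury enolate adds to the aldehyde and protonolysis returns the mercury salt, so a catalytic amount suffices. The closest known reaction type is the mercury-salt-catalysed conversion of ether-protected 6-deoxyhex-5-enopyranosides into 2,3,4-trialkoxy-5-hydroxycyclohexanones. The carbocycle closes by a 6-(enolendo)-exo-trig aldol addition that forms the C2–C3 bond (sugar C-6 to C-1). The single new stereocentre, C3, is set by substrate control: in the chair-like transition state the O4 and O5 substituents are equatorial and the aldehyde oxygen is axial, which places the new hydroxyl trans to O5 and cis to O4, the usual outcome of this reaction (hydroxyl trans to the sugar O-3 substituent). The step needs this diastereoselectivity and chemoselectivity for the enol ether over the allyl ether and the anisyl rings; the first rests on the three fixed ring stereocentres, the second on the far higher nucleophilicity of the enol ether, and both anomers of 12 would converge on the same aldehyde.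

Step 9
Reactants: 15 (2S,3S,4R,5R)-3-(allyloxy)-5-hydroxy-2,4-bis(4-methoxybenzyloxy)cyclohexan-1-one
Product: 16 (2S,3S,4R,5R)-3-(allyloxy)-5-methoxy-2,4-bis(4-methoxybenzyloxy)cyclohexan-1-one
Conditions: Me3OBF4 (3 equiv), 1,8-bis(dimethylamino)naphthalene (3 equiv), 4 Å MS, CH2Cl2, 0 °C → rt
Reagents that add atoms: trimethyloxonium tetrafluoroborate, C[O+](C)C.F[B-](F)(F)F
Why: O-Methylation by an oxonium salt under a hindered, non-nucleophilic base alkylates the only free hydroxyl without generating an enolate, so the β-oxygen should not be eliminated and C3 keeps its configuration.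

Step 10
Reactants: 16 (2S,3S,4R,5R)-3-(allyloxy)-5-methoxy-2,4-bis(4-methoxybenzyloxy)cyclohexan-1-one
Product: 18 (3R,4R,5S,6S)-5-(allyloxy)-3-methoxy-4,6-bis(4-methoxybenzyloxy)cyclohex-1-en-1-yl trifluoromethanesulfonate, via lithium enolate 17 (not isolated)
Conditions: LiN(SiMe3)2 (1.2 equiv), THF, −78 °C; then N-(5-chloro-2-pyridyl)bis(trifluoromethanesulfonimide) (1.3 equiv), −78 °C
Reagents that add atoms: N-(5-chloro-2-pyridyl)bis(trifluoromethanesulfonimide), O=S(=O)(N(c1ccc(Cl)cn1)S(=O)(=O)C(F)(F)F)C(F)(F)F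
Why: Kinetic deprotonation by the hindered amide should take a proton from the unsubstituted C2 methylene and not the alkoxy-bearing C6 methine (whose hydrogen is equatorial when O6 is axial), and the cold lithium enolate is O-sulfonylated before methoxide can leave (enol triflate formation).

Step 11
Reactants: 18 (3R,4R,5S,6S)-5-(allyloxy)-3-methoxy-4,6-bis(4-methoxybenzyloxy)cyclohex-1-en-1-yl trifluoromethanesulfonate
Product: 19 methyl (3R,4R,5R,6R)-5-(allyloxy)-3-methoxy-4,6-bis(4-methoxybenzyloxy)cyclohex-1-ene-1-carboxylate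
Conditions: Pd(OAc)2 (5 mol %), PPh3 (10 mol %), CO (1 atm), MeOH, Et3N, DMF, rt → 50 °C
Reagents that add atoms: carbon monoxide, [C-]#[O+]; methanol, CO
Why: Palladium-catalysed alkoxycarbonylation of an enol triflate (oxidative addition to zerovalent palladium, CO insertion, methanolysis of the acyl complex) installs C7 on C1 with the double bond fixed at C1=C2.

Step 12
Reactants: 19 methyl (3R,4R,5R,6R)-5-(allyloxy)-3-methoxy-4,6-bis(4-methoxybenzyloxy)cyclohex-1-ene-1-carboxylate
Product: 21 methyl (3R,4S,5R,6R)-5-hydroxy-3-methoxy-4,6-bis(4-methoxybenzyloxy)cyclohex-1-ene-1-carboxylate, via prop-1-enyl ether 20 (not isolated)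
Conditions: [Ir(cod)(PMePh2)2]PF6 (3 mol %, activated with H2), THF, rt; then 1 M aq. HCl, rt
Reagents that add atoms: none
Why: Two-stage allyl ether cleavage, in which the cationic iridium hydride isomerises the terminal allyl ether to the enol ether and dilute acid hydrolyses it, should spare the conjugated trisubstituted ring alkene, the methyl ether and the PMB ethers (the C4 descriptor becomes S through a priority change only).

Step 13
Reactants: 21 methyl (3R,4S,5R,6R)-5-hydroxy-3-methoxy-4,6-bis(4-methoxybenzyloxy)cyclohex-1-ene-1-carboxylate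
Product: 22 [(3R,4S,5R,6R)-5-hydroxy-3-methoxy-4,6-bis(4-methoxybenzyloxy)cyclohex-1-en-1-yl]methanol
Conditions: i-Bu2AlH (4 equiv), CH2Cl2, −78 → −20 °C; aq. potassium sodium tartrate work-up
Reagents that add atoms: none
Why: 1,2-Reduction of the conjugated ester by the electrophilic aluminium hydride gives the primary allylic alcohol (O7–H) without touching the ring alkene or the ethers.

Step 14
Reactants: 22 [(3R,4S,5R,6R)-5-hydroxy-3-methoxy-4,6-bis(4-methoxybenzyloxy)cyclohex-1-en-1-yl]methanol; 23 benzoyl chloride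
Product: 24 [(3R,4R,5R,6R)-5-(benzoyloxy)-3-methoxy-4,6-bis(4-methoxybenzyloxy)cyclohex-1-en-1-yl]methyl benzoate
Conditions: 23 (3 equiv), pyridine, DMAP (cat.), CH2Cl2, 0 °C → rt
Reagents that add atoms: benzoyl chloride (23), O=C(Cl)c1ccccc1
Why: DMAP-catalysed acylation esterifies the two free hydroxyls (O7 and O5) while O4 and O6 stay masked as PMB ethers.

Step 15
Reactants: 24 [(3R,4R,5R,6R)-5-(benzoyloxy)-3-methoxy-4,6-bis(4-methoxybenzyloxy)cyclohex-1-en-1-yl]methyl benzoate
Product: 25 [(3R,4R,5R,6R)-5-(benzoyloxy)-4,6-dihydroxy-3-methoxycyclohex-1-en-1-yl]methyl benzoate (CNP0349013.4)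
Conditions: DDQ (3 equiv), CH2Cl2–aq. pH 7 buffer (10:1), 0 °C → rt
Reagents that add atoms: none
Why: Oxidative PMB ether cleavage (benzylic hydride abstraction by DDQ, hydrolysis of the oxocarbenium ions) frees O4 and O6 under neutral conditions, so the benzoates should neither migrate nor hydrolyse.

**Compound list**
1 | methyl α-D-glucopyranoside | CO[C@H]1O[C@H](CO)[C@@H](O)[C@H](O)[C@H]1O | starting material
2 | 4-methoxybenzaldehyde dimethyl acetal | COC(OC)c1ccc(OC)cc1 | starting material
3 | methyl 4,6-O-[(R)-4-methoxybenzylidene]-α-D-glucopyranoside | CO[C@H]1O[C@@H]2CO[C@@H](c3ccc(OC)cc3)O[C@H]2[C@H](O)[C@H]1O | intermediate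
4 | methyl 4,6-O-[(R)-4-methoxybenzylidene]-2-O-(4-toluenesulfonyl)-α-D-glucopyranoside | CO[C@H]1O[C@@H]2CO[C@@H](c3ccc(OC)cc3)O[C@H]2[C@H](O)[C@H]1OS(=O)(=O)c1ccc(C)cc1 | intermediate (not isolated)
5 | methyl 2,3-anhydro-4,6-O-[(R)-4-methoxybenzylidene]-α-D-mannopyranoside | CO[C@H]1O[C@@H]2CO[C@@H](c3ccc(OC)cc3)O[C@H]2[C@@H]2O[C@H]12 | intermediate
6 | allyl alcohol | C=CCO | starting material
7 | methyl 3-O-allyl-4,6-O-[(R)-4-methoxybenzylidene]-α-D-altropyranoside | CO[C@H]1O[C@@H]2CO[C@@H](c3ccc(OC)cc3)O[C@H]2[C@@H](OCC=C)[C@@H]1O | intermediate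
8 | 4-methoxybenzyl chloride | COc1ccc(CCl)cc1 | starting material
9 | methyl 3-O-allyl-2-O-(4-methoxybenzyl)-4,6-O-[(R)-4-methoxybenzylidene]-α-D-altropyranoside | CO[C@H]1O[C@@H]2CO[C@@H](c3ccc(OC)cc3)O[C@H]2[C@@H](OCC=C)[C@@H]1OCc1ccc(OC)cc1 | intermediate
10 | methyl 3-O-allyl-2,4-bis-O-(4-methoxybenzyl)-α-D-altropyranoside | CO[C@H]1O[C@H](CO)[C@@H](OCc2ccc(OC)cc2)[C@@H](OCC=C)[C@@H]1OCc1ccc(OC)cc1 | intermediate
11 | methyl 3-O-allyl-6-deoxy-6-iodo-2,4-bis-O-(4-methoxybenzyl)-α-D-altropyranoside | CO[C@H]1O[C@H](CI)[C@@H](OCc2ccc(OC)cc2)[C@@H](OCC=C)[C@@H]1OCc1ccc(OC)cc1 | intermediate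
12 | methyl 3-O-allyl-6-deoxy-2,4-bis-O-(4-methoxybenzyl)-α-D-arabino-hex-5-enopyranoside | CO[C@H]1OC(=C)[C@@H](OCc2ccc(OC)cc2)[C@@H](OCC=C)[C@@H]1OCc1ccc(OC)cc1 | intermediate
13 | hydroxymercuration adduct of 12: sugar C-5 hemiketal bearing CH2HgOCOCF3 (C-5 configuration undefined) | CO[C@H]1OC(O)(C[Hg]OC(=O)C(F)(F)F)[C@@H](OCc2ccc(OC)cc2)[C@@H](OCC=C)[C@@H]1OCc1ccc(OC)cc1 | intermediate (not isolated)
14 | open-chain 3-O-allyl-6-deoxy-2,4-bis-O-(4-methoxybenzyl)-6-(trifluoroacetoxymercurio)-D-arabino-hexos-5-ulose | FC(F)(F)C(=O)O[Hg]CC(=O)[C@@H](OCc1ccc(OC)cc1)[C@@H](OCC=C)[C@H](OCc1ccc(OC)cc1)C=O | intermediate (not isolated)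
15 | (2S,3S,4R,5R)-3-(allyloxy)-5-hydroxy-2,4-bis(4-methoxybenzyloxy)cyclohexan-1-one | O[C@@H]1CC(=O)[C@@H](OCc2ccc(OC)cc2)[C@@H](OCC=C)[C@@H]1OCc1ccc(OC)cc1 | intermediate
16 | (2S,3S,4R,5R)-3-(allyloxy)-5-methoxy-2,4-bis(4-methoxybenzyloxy)cyclohexan-1-one | CO[C@@H]1CC(=O)[C@@H](OCc2ccc(OC)cc2)[C@@H](OCC=C)[C@@H]1OCc1ccc(OC)cc1 | intermediate
17 | lithium (3R,4R,5S,6S)-5-(allyloxy)-3-methoxy-4,6-bis(4-methoxybenzyloxy)cyclohex-1-en-1-olate | CO[C@@H]1C=C(O[Li])[C@@H](OCc2ccc(OC)cc2)[C@@H](OCC=C)[C@@H]1OCc1ccc(OC)cc1 | intermediate (not isolated)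
18 | (3R,4R,5S,6S)-5-(allyloxy)-3-methoxy-4,6-bis(4-methoxybenzyloxy)cyclohex-1-en-1-yl trifluoromethanesulfonate | CO[C@@H]1C=C(OS(=O)(=O)C(F)(F)F)[C@@H](OCc2ccc(OC)cc2)[C@@H](OCC=C)[C@@H]1OCc1ccc(OC)cc1 | intermediate
19 | methyl (3R,4R,5R,6R)-5-(allyloxy)-3-methoxy-4,6-bis(4-methoxybenzyloxy)cyclohex-1-ene-1-carboxylate | CO[C@@H]1C=C(C(=O)OC)[C@@H](OCc2ccc(OC)cc2)[C@@H](OCC=C)[C@@H]1OCc1ccc(OC)cc1 | intermediate
20 | methyl (3R,4R,5R,6R)-3-methoxy-4,6-bis(4-methoxybenzyloxy)-5-[(E)-prop-1-enyloxy]cyclohex-1-ene-1-carboxylate | CO[C@@H]1C=C(C(=O)OC)[C@@H](OCc2ccc(OC)cc2)[C@@H](O/C=C/C)[C@@H]1OCc1ccc(OC)cc1 | intermediate (not isolated)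
21 | methyl (3R,4S,5R,6R)-5-hydroxy-3-methoxy-4,6-bis(4-methoxybenzyloxy)cyclohex-1-ene-1-carboxylate | CO[C@@H]1C=C(C(=O)OC)[C@@H](OCc2ccc(OC)cc2)[C@@H](O)[C@@H]1OCc1ccc(OC)cc1 | intermediate
22 | [(3R,4S,5R,6R)-5-hydroxy-3-methoxy-4,6-bis(4-methoxybenzyloxy)cyclohex-1-en-1-yl]methanol | CO[C@@H]1C=C(CO)[C@@H](OCc2ccc(OC)cc2)[C@@H](O)[C@@H]1OCc1ccc(OC)cc1 | intermediate
23 | benzoyl chloride | O=C(Cl)c1ccccc1 | starting material
24 | [(3R,4R,5R,6R)-5-(benzoyloxy)-3-methoxy-4,6-bis(4-methoxybenzyloxy)cyclohex-1-en-1-yl]methyl benzoate | CO[C@@H]1C=C(COC(=O)c2ccccc2)[C@@H](OCc2ccc(OC)cc2)[C@@H](OC(=O)c2ccccc2)[C@@H]1OCc1ccc(OC)cc1 | intermediate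
25 | [(3R,4R,5R,6R)-5-(benzoyloxy)-4,6-dihydroxy-3-methoxycyclohex-1-en-1-yl]methyl benzoate (CNP0349013.4) | CO[C@@H]1C=C(COC(=O)c2ccccc2)[C@@H](O)[C@@H](OC(=O)c2ccccc2)[C@@H]1O | target

**Step count**
Total: 15 steps. Longest linear sequence: 15 steps (1 → 25).

**Steps most likely to fail**

Step 10. The C2 enolate may expel the C3 methoxide (E1cB) before it is sulfonylated, or deprotonation may stray to C6. The fallback avoids any enolate and sets out from ketone 16. Condensation with hydrazine (N2H4·H2O, Et3N, EtOH, rt) should give the hydrazone F1. Oxidation with I2 and tetramethylguanidine in THF at 0 °C (Barton vinyl iodide synthesis, through a diazo compound and an iodo carbocation) should give the C1 vinyl iodide F2. Methoxycarbonylation under the conditions of step 11 brings the material back to enoate 19.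

Step 8. The mercury salt may be held back by reversible mercuration of the allyl ether, the aldol closure may show poor facial selectivity, or the β-hydroxy ketone may dehydrate. The fallback forms the same C2–C3 bond without an organomercurial and sets out from enol ether 12. Hydrolysis of the enol ether (0.05 M H2SO4, dioxane–H2O, rt) should give the open-chain keto aldehyde F3, with loss of methanol. An amine-catalysed intramolecular aldol addition (the proline enantiomer that delivers the drawn C3 configuration, DMSO, rt; enamine of the methyl ketone, same 6-(enolendo)-exo-trig closure) returns to hydroxy ketone 15.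

Step 9. Base-induced β-elimination of the C3 oxygen may compete with methylation, or alkylation of the hindered secondary alcohol may stall. The fallback postpones methylation until the ketone is gone and sets out from 15:
- Silylation (Et3SiCl, imidazole, DMF) should give the triethylsilyl ether ketone F4.
- Enolisation and sulfonylation as in step 10 should give the silyloxy enol triflate F5.
- Methoxycarbonylation as in step 11 should give the silyloxy enoate F6.
- HF·pyridine in THF at 0 °C should free the allylic alcohol F7.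
- Methylation of F7 (Me3OBF4, 1,8-bis(dimethylamino)naphthalene, CH2Cl2), where no β-elimination path remains, rejoins the route at enoate 19.

**Further compounds**
F1 | step 10 | hydrazone of ketone 16 at C1 | CO[C@@H]1CC(=NN)[C@@H](OCc2ccc(OC)cc2)[C@@H](OCC=C)[C@@H]1OCc1ccc(OC)cc1
F2 | step 10 | C1 vinyl iodide: 5-(allyloxy)-1-iodo-3-methoxy-4,6-bis(4-methoxybenzyloxy)cyclohex-1-ene, ring configuration as in 18 | CO[C@@H]1C=C(I)[C@@H](OCc2ccc(OC)cc2)[C@@H](OCC=C)[C@@H]1OCc1ccc(OC)cc1
F3 | step 8 | open-chain 3-O-allyl-6-deoxy-2,4-bis-O-(4-methoxybenzyl)-D-arabino-hexos-5-ulose | CC(=O)[C@@H](OCc1ccc(OC)cc1)[C@@H](OCC=C)[C@H](OCc1ccc(OC)cc1)C=O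
F4 | step 9 | O3-triethylsilyl ether of hydroxy ketone 15 | CC[Si](CC)(CC)O[C@@H]1CC(=O)[C@@H](OCc2ccc(OC)cc2)[C@@H](OCC=C)[C@@H]1OCc1ccc(OC)cc1
F5 | step 9 | C1 enol triflate of F4 (double bond C1=C2) | CC[Si](CC)(CC)O[C@@H]1C=C(OS(=O)(=O)C(F)(F)F)[C@@H](OCc2ccc(OC)cc2)[C@@H](OCC=C)[C@@H]1OCc1ccc(OC)cc1
F6 | step 9 | methyl 5-(allyloxy)-4,6-bis(4-methoxybenzyloxy)-3-(triethylsilyloxy)cyclohex-1-ene-1-carboxylate, ring configuration as in 19 | CC[Si](CC)(CC)O[C@@H]1C=C(C(=O)OC)[C@@H](OCc2ccc(OC)cc2)[C@@H](OCC=C)[C@@H]1OCc1ccc(OC)cc1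
F7 | step 9 | methyl 5-(allyloxy)-3-hydroxy-4,6-bis(4-methoxybenzyloxy)cyclohex-1-ene-1-carboxylate, ring configuration as in 19 | O[C@@H]1C=C(C(=O)OC)[C@@H](OCc2ccc(OC)cc2)[C@@H](OCC=C)[C@@H]1OCc1ccc(OC)cc1
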